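In 12 s of stirring, how much of the electrophile leaves its free form in two flasks that differ in their charge of nucleophile?

| flask | electrophile | nucleophile | time |
|---|---|---|---|
| south | 0.80 M | 0.800 M | 12 s |
| north-east | 0.80 M | 1.60 M | 12 s |

    electrophile + nucleophile → acid set free + target (k1 = 1.2 M⁻¹ s⁻¹)
    nucleophile + acid set free ⇌ protonated nucleophile, settled at all times (K2 = 710 M⁻¹)
    electrophile + target ⇌ idle adduct, settled at all times (K3 = 4.8 M⁻¹)
    target ⇌ isomer of the product (K4 = 0.33, k4 = 0.025 s⁻¹)
    nucleophile ⇌ dormant form (K5 = 3.7, k5 = 0.044 s⁻¹)

- in percentages every species weighs as the electrophile in it: one idle adduct counts as two
- for target the idle adduct is counted in
- in an amount of target, one idle adduct counts as one target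
- what has gone from electrophile into another species counts as reacted, even if it can come back
- run time (south): 12 s

1. part of the electrophile that has reacted at the end, south
2. part of the electrophile that has reacted at the end, north-east
3. what raising the concentration of nucleophile from its lowest to its highest value here does to the part of the electrophile that has reacted (changes below 5 percentage points count as none) (no change / it falls / it rises)

Two chemists dispute the south flask. The first reads one nucleophile per electrophile, so with equal charges plain second-order decay should leave a fraction of the reciprocal of one plus 11.5, which makes 92.0% reacted.

The second chemist, whose reckoning I share, objects that K2 times the starting nucleophile is 570, far above one, so the acid set free takes a further nucleophile for each coupling. She therefore defines the coupling budget, f, as the nucleophile charged divided by 2 times the electrophile charged, the fraction of the electrophile that can couple. In south f is 50.0%, below the whole charge, which makes nucleophile the limiting reagent.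

Free electrophile also binds target, and electrophile held in the idle adduct counts as reacted, so she adds a second term to f. In fractions of the charge, the adduct equals 3.84 times free electrophile times free target. A first pass with nothing yet bound gives 0.960, more than the target there is, so she puts the answer back and goes round until it stops, at an adduct of 24.7%. Adding this to f gives 74.7% reacted.

In north-east the budget is 100%, so her reckoning offers a ceiling and goes no further.

The forecast stands on her side, since “Each coupling uses two nucleophiles”. It gives 74.4% (72% to 77%) for south and 95.4% (94% to 96.5%) for north-east, a little under her figures, and says it rises.

The simulation gives 74.1% for south and 95.6% for north-east, so the part reacted it rises by 21 percentage points. The second view stands, and the first chemist's number belongs to a south flask in which nothing binds the acid, where 92.6% reacts.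

At 12.0 s, target and isomer together in south stand at 50.9%, against a budget of 50.0%. With 0.40 M of nucleophile in the north-east flask the budget is 25.0%, the same reckoning gives 42.2%, and that flask shows 46.0%. Neither recipe has come to rest: at 120 s south holds 0.191 M of acid set free, its target and isomer reach 60.7%, and reacted climbs to 81.7% there and to 98.6% in north-east.

(The constants used here are those of an exercise; what happens was integrated by code.)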